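**Retrosynthetic overview**
1. Last bond: E-selective cross-metathesis of a C2-allyl chromene chalcone with 2-methylbut-3-en-2-ol. The acid-labile tertiary allylic alcohol therefore never meets a deprotection.
2. Cinnamoyl group: C6 bromide, then aryllithium plus cinnamaldehyde, then MnO2. C3=C4 comes from late dehydration of a C4 carbinol, and the chromene is kept cool and dark afterwards.
3. Pyran ring: C4–C4a by aryl Grignard addition to a lactol. O1–C8a by intramolecular Pd-catalysed C–O coupling of the intact tertiary alcohol, which retains configuration.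
4. C2 stereocentre: (S)-mevalonolactone, from hydrolase (pig liver esterase) desymmetrisation of prochiral dimethyl 3-hydroxy-3-methylglutarate. The ester arm becomes C3–C4 and the acid arm becomes the side chain.
5. Ring order: both benzene rings are bought. The dihydropyran is closed in step 10 and dehydrated to the 2H-pyran in step 18.

**Assumption:** pig liver esterase gives the (S)-half-ester 3 in high ee, as is established for this substrate, and the ee is checked on lactone 5. If a batch gave the antipode, LiBH4 reduction of the ester arm instead of BH3 reduction of the acid arm would give the same lactone 5. The lactol, C4 and carbinol epimers are carried as mixtures because those centres are destroyed later.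

**Step 1**
Reactants: 1 3-hydroxy-3-methylglutaric acid
Product: 2 dimethyl 3-hydroxy-3-methylglutarate
Conditions: MeOH, H2SO4 (cat.), rt, 24 h
Reagents that add atoms: methanol, CO
Why: Fischer esterification at room temperature esterifies both equivalent acids without dehydrating the tertiary carbinol and gives the achiral, prochiral diester.

**Step 2**
Reactants: 2 dimethyl 3-hydroxy-3-methylglutarate
Product: 3 (3S)-3-hydroxy-5-methoxy-3-methyl-5-oxopentanoic acid
Conditions: pig liver esterase (carboxylesterase, serine hydrolase, EC 3.1.1.1), 0.1 M phosphate buffer pH 7.5, 25 °C, pH-stat 1 M NaOH (1.0 equiv); then HCl to pH 2.5, EtOAc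
Reagents that add atoms: water, O
Why: Enzymatic desymmetrisation (enantiotopic-group-selective ester hydrolysis), in which the chiral active site cleaves only the pro-R CH2CO2Me arm and stops at the mono-acid, sets the quaternary carbinol centre (future C2) as S by asymmetric biocatalysis.

**Step 3**
Reactants: 3 (3S)-half-ester
Product: 5 (4S)-4-hydroxy-4-methyloxan-2-one [(S)-mevalonolactone], via methyl (3S)-3,5-dihydroxy-3-methylpentanoate 4 (not isolated)
Conditions: BH3·SMe2, THF, 0 °C → rt; MeOH quench; p-TsOH (cat.), CH2Cl2, rt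
Reagents that add atoms: none
Why: Chemoselective borane reduction of the free acid beside the ester, followed by lactonisation of the 5-hydroxy ester, leaves the stereocentre untouched and fixes the ester arm as future C3–C4 and the acid arm as future side chain.

**Step 4**
Reactants: 5 (S)-mevalonolactone
Product: 6 (4S)-4-methyl-4-(trimethylsilyloxy)oxan-2-one
Conditions: TMSCl, imidazole, CH2Cl2, 0 °C → rt
Reagents that add atoms: chlorotrimethylsilane, C[Si](C)(C)Cl
Why: Silyl ether protection with the small TMS group caps the tertiary alcohol under mild base, making the next intermediates extractable and blocking retro-aldol and dehydration.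

**Step 5**
Reactants: 6 TMS-mevalonolactone
Product: 7 (4S)-4-methyl-4-(trimethylsilyloxy)oxan-2-ol (lactol, anomers)
Conditions: DIBAL-H (1.1 equiv), CH2Cl2, −78 °C; MeOH, then Na2SO4·10H2O
Reagents that add atoms: none
Why: DIBAL-H partial reduction of a δ-lactone stops at the stable tetrahedral aluminate at −78 °C and gives the lactol, a masked aldehyde on the future C4 arm.

**Step 6**
Reactants: 8 2-bromobenzene-1,4-diol
Product: 9 2-bromo-1,4-bis(methoxymethoxy)benzene
Conditions: MOMCl (2.5 equiv), i-Pr2NEt, CH2Cl2, 0 °C → rt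
Reagents that add atoms: chloromethyl methyl ether, COCCl
Why: O-alkylation (MOM acetal protection) gives base- and organometal-stable phenol ethers that also direct the following metalation.

**Step 7**
Reactants: 9 2-bromo-1,4-bis(methoxymethoxy)benzene
Product: 11 2-bromo-3-iodo-1,4-bis(methoxymethoxy)benzene, via [2-bromo-3,6-bis(methoxymethoxy)phenyl]lithium 10 (not isolated)
Conditions: LDA (1.1 equiv), THF, −78 °C, 45 min; I2, −78 °C
Reagents that add atoms: iodine, II
Why: In this directed ortho-metalation LDA removes only the proton flanked by Br and OMOM, the sole C–H acidic enough, and the fast iodine quench at −78 °C outruns aryne formation.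

**Step 8**
Reactants: 11 2-bromo-3-iodo-1,4-bis(methoxymethoxy)benzene (2.4 equiv); 7 lactol
Product: 14 (3S)-1-[2-bromo-3,6-bis(methoxymethoxy)phenyl]-3-methylpentane-1,3,5-triol (C1 epimers), via [2-bromo-3,6-bis(methoxymethoxy)phenyl]magnesium chloride 12 (not isolated), via (3S)-1-[2-bromo-3,6-bis(methoxymethoxy)phenyl]-3-methyl-3-(trimethylsilyloxy)pentane-1,5-diol 13 (not isolated)
Conditions: i-PrMgCl·LiCl, THF, −25 °C, 1 h; add 7, −25 → 0 °C; aq NH4Cl; crude: K2CO3 (cat.), MeOH, rt
Reagents that add atoms: none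
Why: Selective iodine–magnesium exchange (turbo-Grignard) gives an o-bromoaryl Grignard that is stable at 0 °C and adds to the ring-opened lactol (Grignard addition), and methanolysis then removes the TMS group wherever it has migrated; the new carbinol centre is unselective and irrelevant.

**Step 9**
Reactants: 14 triol
Product: 15 (3S)-1-[2-bromo-3,6-bis(methoxymethoxy)phenyl]-1,5-bis(tert-butyldimethylsilyloxy)-3-methylpentan-3-ol
Conditions: TBSCl (2.6 equiv), imidazole, DMAP (cat.), DMF, rt → 35 °C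
Reagents that add atoms: tert-butyldimethylsilyl chloride, CC(C)(C)[Si](C)(C)Cl
Why: Selective silylation works because TBSCl/imidazole silylates primary and secondary alcohols but not tertiary ones, leaving exactly the hydroxyl needed for ring closure free.

**Step 10**
Reactants: 15 bis-TBS bromo alcohol
Product: 16 (2S)-4-(tert-butyldimethylsilyloxy)-2-[2-(tert-butyldimethylsilyloxy)ethyl]-5,8-bis(methoxymethoxy)-2-methyl-3,4-dihydro-2H-chromene
Conditions: Pd2(dba)3 (2.5 mol %), t-BuXPhos (6 mol %), Cs2CO3 (1.5 equiv), toluene, 85 °C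
Reagents that add atoms: none
Why: In this intramolecular Buchwald–Hartwig C–O coupling the tertiary alkoxide has no β-hydrogen on its carbinol carbon to lose and closes a six-membered ring, and because only the O–H and C–Br bonds change, C2 keeps its configuration.

**Step 11**
Reactants: 16 chroman
Product: 17 (2S)-6-bromo-4-(tert-butyldimethylsilyloxy)-2-[2-(tert-butyldimethylsilyloxy)ethyl]-5,8-bis(methoxymethoxy)-2-methyl-3,4-dihydro-2H-chromene
Conditions: NBS (1.02 equiv), MeCN, −10 → 0 °C, dark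
Reagents that add atoms: N-bromosuccinimide, O=C1CCC(=O)N1Br
Why: Electrophilic aromatic bromination goes to C6, which is para to ring O1 and ortho to the 5-OMOM group (the usual site of 1,2,4-trialkoxybenzenes), whereas C7 is activated by only one ortho alkoxy group.

**Step 12**
Reactants: 17 bromochroman
Product: 18 2-[(2S)-6-bromo-4-(tert-butyldimethylsilyloxy)-5,8-bis(methoxymethoxy)-2-methyl-3,4-dihydro-2H-chromen-2-yl]ethanol
Conditions: HF·pyridine, pyridine, THF, 0 °C
Reagents that add atoms: none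
Why: Buffered HF·pyridine desilylation cleaves the unhindered primary TBS ether much faster than the hindered secondary benzylic one and spares the MOM ethers.

**Step 13**
Reactants: 18 primary alcohol
Product: 19 [(2R)-6-bromo-4-(tert-butyldimethylsilyloxy)-5,8-bis(methoxymethoxy)-2-methyl-3,4-dihydro-2H-chromen-2-yl]acetaldehyde (same spatial arrangement; the descriptor changes by CIP ranking only)
Conditions: TEMPO (10 mol %), PhI(OAc)2 (1.1 equiv), CH2Cl2, rt
Reagents that add atoms: none
Why: TEMPO/PhI(OAc)2 oxoammonium oxidation stops at the aldehyde under base-free conditions, so the β-aryloxy aldehyde cannot undergo E1cB ring opening.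

**Step 14**
Reactants: 19 aldehyde
Product: 20 (2S)-2-allyl-6-bromo-4-(tert-butyldimethylsilyloxy)-5,8-bis(methoxymethoxy)-2-methyl-3,4-dihydro-2H-chromene
Conditions: Ph3PCH3Br, KHMDS, THF, 0 °C; then 19, −78 → 0 °C
Reagents that add atoms: methyltriphenylphosphonium bromide, C[P+](c1ccccc1)(c1ccccc1)c1ccccc1.[Br-]
Why: In this Wittig methylenation carbonyl addition of the unstabilised ylide at low temperature is faster than α-deprotonation, as is known for chroman-2-ylacetaldehydes, and gives the allyl group without touching C2.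

**Step 15**
Reactants: 20 allyl bromochroman; 21 (E)-cinnamaldehyde
Product: 23 (E)-1-[(2S)-2-allyl-4-(tert-butyldimethylsilyloxy)-5,8-bis(methoxymethoxy)-2-methyl-3,4-dihydro-2H-chromen-6-yl]-3-phenylprop-2-en-1-ol (carbinol epimers), via [(2S)-2-allyl-4-(tert-butyldimethylsilyloxy)-5,8-bis(methoxymethoxy)-2-methyl-3,4-dihydro-2H-chromen-6-yl]lithium 22 (not isolated)
Conditions: n-BuLi (1.05 equiv), THF, −78 °C, 15 min; 21, −78 °C; aq NH4Cl
Reagents that add atoms: none
Why: Bromine–lithium exchange is faster than any deprotonation at −78 °C, and the OMOM-chelated aryllithium adds 1,2 to the enal.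

**Step 16**
Reactants: 23 allylic/benzylic alcohol
Product: 24 (E)-1-[(2S)-2-allyl-4-(tert-butyldimethylsilyloxy)-5,8-bis(methoxymethoxy)-2-methyl-3,4-dihydro-2H-chromen-6-yl]-3-phenylprop-2-en-1-one
Conditions: activated MnO2 (15 equiv), CH2Cl2, rt
Reagents that add atoms: none
Why: MnO2 oxidation is selective for the doubly activated (allylic and benzylic) carbinol and gives the chalcone under neutral conditions with the E alkene retained.

**Step 17**
Reactants: 24 silyl chalcone
Product: 25 (E)-1-[(2S)-2-allyl-4-hydroxy-5,8-bis(methoxymethoxy)-2-methyl-3,4-dihydro-2H-chromen-6-yl]-3-phenylprop-2-en-1-one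
Conditions: TBAF, AcOH (1:1), THF, rt → 40 °C
Reagents that add atoms: none
Why: Fluoride desilylation buffered with AcOH frees the C4 alcohol without exposing the enone to strongly basic fluoride, and mild heating is harmless because the ring is still saturated.

**Step 18**
Reactants: 25 chroman-4-ol
Product: 27 (E)-1-[(2S)-2-allyl-5,8-bis(methoxymethoxy)-2-methyl-2H-chromen-6-yl]-3-phenylprop-2-en-1-one, via (2S)-2-allyl-5,8-bis(methoxymethoxy)-2-methyl-6-[(E)-3-phenylprop-2-enoyl]-3,4-dihydro-2H-chromen-4-yl methanesulfonate 26 (not isolated)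
Conditions: MsCl (1.5 equiv), Et3N (4 equiv), CH2Cl2, 0 °C → rt, dark
Reagents that add atoms: none
Why: Mesylation–elimination succeeds because the benzylic mesylate, flanked by two ortho oxygen donors, loses MsOH at or below room temperature to give the conjugated C3=C4 bond, which keeps the now allylic C2 centre away from heat and acid.

**Step 19**
Reactants: 27 bis-MOM chromene chalcone
Product: 28 (E)-1-[(2S)-2-allyl-5,8-dihydroxy-2-methyl-2H-chromen-6-yl]-3-phenylprop-2-en-1-one
Conditions: 2 M aq HCl (cat.), MeOH, rt, Ar, dark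
Reagents that add atoms: none
Why: Acid-catalysed acetal exchange (standard MOM cleavage for chromenochalcones) at room temperature frees both phenols before any tertiary allylic alcohol is present, and it is too mild for flavanone closure.

**Step 20**
Reactants: 28 allyl chromene chalcone; 29 2-methylbut-3-en-2-ol (8 equiv)
Product: 30 (E)-1-{(2S)-5,8-dihydroxy-2-[(2E)-4-hydroxy-4-methylpent-2-en-1-yl]-2-methyl-2H-chromen-6-yl}-3-phenylprop-2-en-1-one (target)
Conditions: Hoveyda–Grubbs II (5 mol %), CH2Cl2, 35 °C, Ar, dark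
Reagents that add atoms: none
Why: Olefin cross-metathesis of a type I terminal alkene with a type II free tertiary allylic alcohol is selective and E-selective, while the hindered ring alkene and the enone are spectators and C2 is untouched.

**Compound list**
1 | 3-hydroxy-3-methylglutaric acid | CC(O)(CC(=O)O)CC(=O)O | starting material
2 | dimethyl 3-hydroxy-3-methylglutarate | COC(=O)CC(C)(O)CC(=O)OC | intermediate
3 | (3S)-3-hydroxy-5-methoxy-3-methyl-5-oxopentanoic acid | C[C@](O)(CC(=O)O)CC(=O)OC | intermediate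
4 | methyl (3S)-3,5-dihydroxy-3-methylpentanoate | C[C@](O)(CCO)CC(=O)OC | intermediate
5 | (4S)-4-hydroxy-4-methyloxan-2-one | C[C@]1(O)CCOC(=O)C1 | intermediate
6 | (4S)-4-methyl-4-(trimethylsilyloxy)oxan-2-one | C[C@]1(O[Si](C)(C)C)CCOC(=O)C1 | intermediate
7 | (4S)-4-methyl-4-(trimethylsilyloxy)oxan-2-ol | C[C@]1(O[Si](C)(C)C)CCOC(O)C1 | intermediate
8 | 2-bromobenzene-1,4-diol | Oc1ccc(O)c(Br)c1 | starting material
9 | 2-bromo-1,4-bis(methoxymethoxy)benzene | COCOc1ccc(OCOC)c(Br)c1 | intermediate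
10 | [2-bromo-3,6-bis(methoxymethoxy)phenyl]lithium | [Li]c1c(Br)c(OCOC)ccc1OCOC | intermediate
11 | 2-bromo-3-iodo-1,4-bis(methoxymethoxy)benzene | COCOc1ccc(OCOC)c(I)c1Br | intermediate
12 | [2-bromo-3,6-bis(methoxymethoxy)phenyl]magnesium chloride | COCOc1ccc(OCOC)c([Mg]Cl)c1Br | intermediate
13 | (3S)-1-[2-bromo-3,6-bis(methoxymethoxy)phenyl]-3-methyl-3-(trimethylsilyloxy)pentane-1,5-diol | C[C@](O[Si](C)(C)C)(CCO)CC(O)c1c(Br)c(OCOC)ccc1OCOC | intermediate
14 | (3S)-1-[2-bromo-3,6-bis(methoxymethoxy)phenyl]-3-methylpentane-1,3,5-triol | C[C@](O)(CCO)CC(O)c1c(Br)c(OCOC)ccc1OCOC | intermediate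
15 | (3S)-1-[2-bromo-3,6-bis(methoxymethoxy)phenyl]-1,5-bis(tert-butyldimethylsilyloxy)-3-methylpentan-3-ol | C[C@](O)(CCO[Si](C)(C)C(C)(C)C)CC(O[Si](C)(C)C(C)(C)C)c1c(Br)c(OCOC)ccc1OCOC | intermediate
16 | (2S)-4-(TBSO)-2-[2-(TBSO)ethyl]-5,8-bis(methoxymethoxy)-2-methyl-3,4-dihydro-2H-chromene | C[C@]1(CCO[Si](C)(C)C(C)(C)C)CC(O[Si](C)(C)C(C)(C)C)c2c(OCOC)ccc(OCOC)c2O1 | intermediate
17 | (2S)-6-bromo-4-(TBSO)-2-[2-(TBSO)ethyl]-5,8-bis(methoxymethoxy)-2-methyl-3,4-dihydro-2H-chromene | C[C@]1(CCO[Si](C)(C)C(C)(C)C)CC(O[Si](C)(C)C(C)(C)C)c2c(OCOC)c(Br)cc(OCOC)c2O1 | intermediate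
18 | 2-[(2S)-6-bromo-4-(TBSO)-5,8-bis(methoxymethoxy)-2-methyl-3,4-dihydro-2H-chromen-2-yl]ethanol | C[C@]1(CCO)CC(O[Si](C)(C)C(C)(C)C)c2c(OCOC)c(Br)cc(OCOC)c2O1 | intermediate
19 | [(2R)-6-bromo-4-(TBSO)-5,8-bis(methoxymethoxy)-2-methyl-3,4-dihydro-2H-chromen-2-yl]acetaldehyde | C[C@]1(CC=O)CC(O[Si](C)(C)C(C)(C)C)c2c(OCOC)c(Br)cc(OCOC)c2O1 | intermediate
20 | (2S)-2-allyl-6-bromo-4-(TBSO)-5,8-bis(methoxymethoxy)-2-methyl-3,4-dihydro-2H-chromene | C[C@]1(CC=C)CC(O[Si](C)(C)C(C)(C)C)c2c(OCOC)c(Br)cc(OCOC)c2O1 | intermediate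
21 | (E)-cinnamaldehyde | O=C/C=C/c1ccccc1 | starting material
22 | [(2S)-2-allyl-4-(TBSO)-5,8-bis(methoxymethoxy)-2-methyl-3,4-dihydro-2H-chromen-6-yl]lithium | C[C@]1(CC=C)CC(O[Si](C)(C)C(C)(C)C)c2c(OCOC)c([Li])cc(OCOC)c2O1 | intermediate
23 | (E)-1-[(2S)-2-allyl-4-(TBSO)-5,8-bis(methoxymethoxy)-2-methyl-3,4-dihydro-2H-chromen-6-yl]-3-phenylprop-2-en-1-ol | C[C@]1(CC=C)CC(O[Si](C)(C)C(C)(C)C)c2c(OCOC)c(C(O)/C=C/c3ccccc3)cc(OCOC)c2O1 | intermediate
24 | (E)-1-[(2S)-2-allyl-4-(TBSO)-5,8-bis(methoxymethoxy)-2-methyl-3,4-dihydro-2H-chromen-6-yl]-3-phenylprop-2-en-1-one | C[C@]1(CC=C)CC(O[Si](C)(C)C(C)(C)C)c2c(OCOC)c(C(=O)/C=C/c3ccccc3)cc(OCOC)c2O1 | intermediate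
25 | (E)-1-[(2S)-2-allyl-4-hydroxy-5,8-bis(methoxymethoxy)-2-methyl-3,4-dihydro-2H-chromen-6-yl]-3-phenylprop-2-en-1-one | C[C@]1(CC=C)CC(O)c2c(OCOC)c(C(=O)/C=C/c3ccccc3)cc(OCOC)c2O1 | intermediate
26 | (2S)-2-allyl-5,8-bis(methoxymethoxy)-2-methyl-6-[(E)-3-phenylprop-2-enoyl]-3,4-dihydro-2H-chromen-4-yl methanesulfonate | C[C@]1(CC=C)CC(OS(C)(=O)=O)c2c(OCOC)c(C(=O)/C=C/c3ccccc3)cc(OCOC)c2O1 | intermediate
27 | (E)-1-[(2S)-2-allyl-5,8-bis(methoxymethoxy)-2-methyl-2H-chromen-6-yl]-3-phenylprop-2-en-1-one | C[C@]1(CC=C)C=Cc2c(OCOC)c(C(=O)/C=C/c3ccccc3)cc(OCOC)c2O1 | intermediate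
28 | (E)-1-[(2S)-2-allyl-5,8-dihydroxy-2-methyl-2H-chromen-6-yl]-3-phenylprop-2-en-1-one | C[C@]1(CC=C)C=Cc2c(O)c(C(=O)/C=C/c3ccccc3)cc(O)c2O1 | intermediate
29 | 2-methylbut-3-en-2-ol | C=CC(C)(C)O | starting material
30 | (E)-1-{(2S)-5,8-dihydroxy-2-[(2E)-4-hydroxy-4-methylpent-2-en-1-yl]-2-methyl-2H-chromen-6-yl}-3-phenylprop-2-en-1-one | CC(C)(O)/C=C/C[C@@]1(C)C=Cc2c(O)c(C(=O)/C=C/c3ccccc3)cc(O)c2O1 | target

**Total steps:** 20. **Longest linear sequence:** 18 (steps 1–5, then 8–20). Steps 6–7 form the arene branch.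

**Three steps most likely to fail**

**Step 10 (Pd C–O coupling).** The aryl bromide is electron-rich and di-ortho-substituted, so slow oxidative addition or hydrodebromination is possible. The fallback replaces the cross-coupling with an intramolecular SNAr on an aryl fluoride. It sets out from lactol 7 and comes back at chroman 16.
- Commercial 2-fluorohydroquinone is protected (MOMCl, i-Pr2NEt) to give 2-fluoro-1,4-bis(methoxymethoxy)benzene F1.
- n-BuLi (THF, −78 °C) metalates between F and OMOM to give [2-fluoro-3,6-bis(methoxymethoxy)phenyl]lithium F2.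
- MgBr2·OEt2 converts this into [2-fluoro-3,6-bis(methoxymethoxy)phenyl]magnesium bromide F3.
- F3 adds to 7 to give (3S)-1-[2-fluoro-3,6-bis(methoxymethoxy)phenyl]-3-methyl-3-(trimethylsilyloxy)pentane-1,5-diol F4.
- K2CO3/MeOH then gives (3S)-1-[2-fluoro-3,6-bis(methoxymethoxy)phenyl]-3-methylpentane-1,3,5-triol F5.
- TBSCl/imidazole gives (3S)-1-[2-fluoro-3,6-bis(methoxymethoxy)phenyl]-1,5-bis(tert-butyldimethylsilyloxy)-3-methylpentan-3-ol F6.
- KHMDS (toluene–THF, 60–90 °C) forms the tertiary potassium alkoxide, which displaces fluoride. The ortho-OMOM group binds K+ and helps inductively. The C2–O bond is again untouched, and the product is 16.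

**Step 19 (acidic MOM removal on the chromene chalcone).** The risks are ionisation of the allylic C2–O bond with loss of ee, addition of MeOH to C3=C4, and flavanone formation. The fallback avoids Brønsted acid and re-orders the end-game. It sets out from 27 and comes back at 30.
- TESOTf/2,2′-bipyridyl (CH2Cl2, 0 °C → rt) exchanges both aryl MOM ethers directly for silyl ethers. This gives (E)-1-[(2S)-2-allyl-2-methyl-5,8-bis(triethylsilyloxy)-2H-chromen-6-yl]-3-phenylprop-2-en-1-one F7.
- Cross-metathesis of F7 with 29 (Hoveyda–Grubbs II, CH2Cl2, 35 °C) gives (E)-1-{(2S)-2-[(2E)-4-hydroxy-4-methylpent-2-en-1-yl]-2-methyl-5,8-bis(triethylsilyloxy)-2H-chromen-6-yl}-3-phenylprop-2-en-1-one F8.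
- Et3N·3HF (THF, 0 °C) removes the phenolic TES groups without harming the tertiary allylic alcohol and gives 30.

**Step 20 (metathesis on the free hydroquinone / 2′-hydroxychalcone).** The risks are catalyst deactivation by the chelating phenols, air oxidation, and allyl isomerisation. The fallback masks the phenols as esters and unmasks them enzymatically at neutral pH. It sets out from 28 and comes back at 30.
- Ac2O/pyridine (DMAP cat., 0 °C) gives (2S)-2-allyl-2-methyl-6-[(E)-3-phenylprop-2-enoyl]-2H-chromene-5,8-diyl diacetate F9.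
- Cross-metathesis of F9 with 29 gives (2S)-2-[(2E)-4-hydroxy-4-methylpent-2-en-1-yl]-2-methyl-6-[(E)-3-phenylprop-2-enoyl]-2H-chromene-5,8-diyl diacetate F10.
- Immobilised Candida antarctica lipase B (a triacylglycerol lipase, serine hydrolase) with n-BuOH in MTBE at 30 °C transfers both activated aryl acetates to butanol and releases 30. No acid or base is involved.

**Further compounds**
F1 | step 10 | 2-fluoro-1,4-bis(methoxymethoxy)benzene | COCOc1ccc(OCOC)c(F)c1
F2 | step 10 | [2-fluoro-3,6-bis(methoxymethoxy)phenyl]lithium | [Li]c1c(F)c(OCOC)ccc1OCOC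
F3 | step 10 | [2-fluoro-3,6-bis(methoxymethoxy)phenyl]magnesium bromide | Br[Mg]c1c(F)c(OCOC)ccc1OCOC
F4 | step 10 | (3S)-1-[2-fluoro-3,6-bis(methoxymethoxy)phenyl]-3-methyl-3-(trimethylsilyloxy)pentane-1,5-diol | C[C@](O[Si](C)(C)C)(CCO)CC(O)c1c(F)c(OCOC)ccc1OCOC
F5 | step 10 | (3S)-1-[2-fluoro-3,6-bis(methoxymethoxy)phenyl]-3-methylpentane-1,3,5-triol | C[C@](O)(CCO)CC(O)c1c(F)c(OCOC)ccc1OCOC
F6 | step 10 | (3S)-1-[2-fluoro-3,6-bis(methoxymethoxy)phenyl]-1,5-bis(tert-butyldimethylsilyloxy)-3-methylpentan-3-ol | C[C@](O)(CCO[Si](C)(C)C(C)(C)C)CC(O[Si](C)(C)C(C)(C)C)c1c(F)c(OCOC)ccc1OCOC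
F7 | step 19 | (E)-1-[(2S)-2-allyl-2-methyl-5,8-bis(triethylsilyloxy)-2H-chromen-6-yl]-3-phenylprop-2-en-1-one | C[C@]1(CC=C)C=Cc2c(O[Si](CC)(CC)CC)c(C(=O)/C=C/c3ccccc3)cc(O[Si](CC)(CC)CC)c2O1
F8 | step 19 | (E)-1-{(2S)-2-[(2E)-4-hydroxy-4-methylpent-2-en-1-yl]-2-methyl-5,8-bis(triethylsilyloxy)-2H-chromen-6-yl}-3-phenylprop-2-en-1-one | CC(C)(O)/C=C/C[C@@]1(C)C=Cc2c(O[Si](CC)(CC)CC)c(C(=O)/C=C/c3ccccc3)cc(O[Si](CC)(CC)CC)c2O1
F9 | step 20 | (2S)-2-allyl-2-methyl-6-[(E)-3-phenylprop-2-enoyl]-2H-chromene-5,8-diyl diacetate | C[C@]1(CC=C)C=Cc2c(OC(C)=O)c(C(=O)/C=C/c3ccccc3)cc(OC(C)=O)c2O1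
F10 | step 20 | (2S)-2-[(2E)-4-hydroxy-4-methylpent-2-en-1-yl]-2-methyl-6-[(E)-3-phenylprop-2-enoyl]-2H-chromene-5,8-diyl diacetate | CC(C)(O)/C=C/C[C@@]1(C)C=Cc2c(OC(C)=O)c(C(=O)/C=C/c3ccccc3)cc(OC(C)=O)c2O1
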